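Thursday's flask could not have made 57.0% of left-handed product, more than the half of the charge that was left-handed substrate, from left-handed substrate as charged, so I concluded that the two substrates were exchanging hands while reagent captured them.

| flask | left-handed substrate | right-handed substrate | reagent | remark | time |
|---|---|---|---|---|---|
| Monday's | 10 mM | 10 mM | 15 mM | run made earlier |  |
| Thursday's | 10 mM | 10 mM | 89 mM | run made earlier |  |
| alpha | 10 mM | 10 mM | 20.0 mM |  | 5.0 min |
| gamma | 10 mM | 10 mM | 12.0 mM |  | 5.0 min |
| epsilon | 10 mM | 10 mM | 80.0 mM |  | 5.0 min |
| delta | 10 mM | 10 mM | 60.0 mM |  | 5.0 min |
| theta | 10 mM | 10 mM | 40.0 mM |  | 5.0 min |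

- Monday's (time / min: left-handed product / %, right-handed product / %): 0.200: 8.1, 3.3; 0.417: 13.8, 5.5; 0.667: 20.3, 8.4; 1.33: 29.3, 12.5; 2.50: 38.2, 16.6
- Thursday's (time / min: left-handed product / %, right-handed product / %): 0.200: 33.3, 15.9; 0.667: 51.6, 33.6; 1.33: 55.7, 40.2; 2.00: 57.0, 42.2; 2.50: 56.9, 42.0

(standard deviation of a reading: 0.3 percentage points)

- reagent is single-handed; left-handed substrate and right-handed substrate are mirror images of each other, charged as a racemate, each of them at the stated concentration
- what was read earlier has a scatter of 0.3 percentage points, one standard deviation
- the handed part of reagent does not stay in what it makes, so the products of the two hands are mirror images too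

- all flasks from highest to lowest share of left-handed product in all that became left-handed product or right-handed product, at 5.0 min (alpha / gamma / epsilon / delta / theta)
- the share of left-handed product in all that became left-handed product or right-handed product of the flask you put first, at 5.0 min
- the share of left-handed product in all that became left-handed product or right-handed product of the flask you put last, at 5.0 min

I first asked how strongly reagent prefers the left hand. Counting capture and no exchange in Thursday's first reading, I had the two hands falling at 5.48 min⁻¹ and 1.91 min⁻¹, which I read as a selectivity factor s of 2.87.

I then asked how exchange compares with capture. I called x the rate of capture of left-handed substrate over the rate at which a difference between the substrates decays, and P and Q the left-handed and right-handed products. Integrating both substrates to their end with reagent held steady gave P/Q = (s+x)/(1+x). Thursday's ratio of 1.35, with a mean reagent of 79.0 mM (the charge less half of what the substrates consume), gave x = 4.32. That made 18.3 mM my reading of the crossover reagent B×, the level at which capture of left-handed substrate keeps pace with exchange, and I took x in each new flask as its mean reagent over B×.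

Last I asked what that mean is at 5.0 min. Thursday's readings had stopped moving within their scatter by 2.00 min, and for epsilon, given longer than that, I took a mean reagent of 70.0 mM, so x = 3.83 and a left-handed share of 58.1%. In gamma reagent is the limiting reagent, less than the substrates together, so I took half its charge, giving x = 0.328 and a share of 70.7%, which I held as a rough estimate, since that charge cannot carry the substrates to their end. The means I took for alpha, theta and delta, 10.0 mM, 30.0 mM and 50.0 mM, rise in that order and lie above gamma's and below epsilon's, so I ranked the shares from gamma down through these to epsilon.

The forecast gave gamma > alpha > theta > delta > epsilon, with 70.9% (69.8% to 72%) and 57.9% (57.2% to 58.8%), on the ground that “Less reagent means slower capture relative to racemisation”. The flasks gave gamma > alpha > theta > delta > epsilon, with 70.7% and 58.0%.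

    reagent + right-handed substrate → right-handed product (k = 0.390 M⁻¹ s⁻¹)
    left-handed substrate ⇌ achiral form (K = 0.0110, k = 0.0198 s⁻¹)
    reagent + left-handed substrate → left-handed product (k = 1.07 M⁻¹ s⁻¹)
    right-handed substrate ⇌ achiral form (K = 0.0110, k = 0.0198 s⁻¹)
    reagent → decomposition product (k = 6.31 × 10⁻⁶ s⁻¹)

The hands exchanged through the achiral form, which stood at 0.246% of the substrates charged in gamma at 5.00 min. For the neighbour of gamma charged with 48 mM of reagent I took a mean reagent of 38.0 mM, so B× gave x = 2.08 and a share of 61.6%, and that flask stood at 61.8%.

The numbers in the tables are simulated with constants of no real substance.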